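**Retrosynthetic overview**
- Last step: removal of the side-chain silyl ether. Before that, both rings are made in one flask from an acyclic 2-(oxiranyl)acrylate that carries the C6 enal.
- Ring order in that flask: Pd(0) opens the allylic C7–O bond and the freed O8 closes the γ-lactone on C12. The resulting butenolide allylzinc then closes C6–C7 to give the ten-membered ring.
- The vinyl epoxide comes from an (R)-α-chloroaldehyde and an α-metallated acrylate (C7–C11 bond). Epoxide closure inverts C8, the only stereocentre set by a catalyst.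
- The C3–C4 bond is made by B-alkyl Suzuki coupling of a 1,3-dienol with a 2-bromoallylic ester that already carries the side chain.
- The dienol comes from pent-4-yn-1-ol (carboalumination/vinylation sets 1(10)-E). The bromide comes from 4-bromofuranone, whose ring fixes the C4=C5 geometry.

Assumption: locants C1–C15 follow germacrane numbering (C6 carbinol, C7, C8 lactone carbinol, C12 lactone C=O, C13 exocyclic CH2, C15 acyloxymethyl). The target SMILES reads as 6R,7S,8S, a trans-fused lactone with 6,7-anti relationship. All numbered starting materials are taken as purchasable.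

**Step 1**
Reactants: 1 (tert-butyldimethylsilyloxy)acetaldehyde; 2 ethyl 2-(triphenylphosphoranylidene)propanoate
Product: 3 ethyl (E)-4-(tert-butyldimethylsilyloxy)-2-methylbut-2-enoate
Conditions: CH2Cl2, rt
Reagents that add atoms: none
Why: Wittig olefination with a stabilised α-methyl ylide gives the trisubstituted enoate with high E selectivity (ester trans to CH2OTBS), which is the side-chain geometry of the target.

**Step 2**
Reactants: 3 ethyl (E)-4-(tert-butyldimethylsilyloxy)-2-methylbut-2-enoate
Product: 4 (E)-4-(tert-butyldimethylsilyloxy)-2-methylbut-2-enoic acid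
Conditions: LiOH, THF/MeOH/H2O, rt; 1 M HCl to pH 4
Reagents that add atoms: lithium hydroxide [Li+].[OH-]
Why: Saponification of an unhindered ethyl ester, under which the primary TBS ether and the E-alkene are stable.

**Step 3**
Reactants: 5 4-bromofuran-2(5H)-one
Product: 6 (E)-2-bromobut-2-ene-1,4-diol (the two CH2OH groups cis)
Conditions: DIBAL-H (3.2 equiv), CH2Cl2, −78 → 0 °C; Rochelle salt
Reagents that add atoms: none
Why: Exhaustive 1,2-reduction of the lactone (lactone → lactol → diol) spares the vinyl bromide, and the cyclic origin of the alkene forces the CH2OH groups cis, so Br (later C3) is trans to the future C6.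

**Step 4**
Reactants: 6 (E)-2-bromobut-2-ene-1,4-diol
Product: 7 (E)-2-bromo-4-(triethylsilyloxy)but-2-en-1-ol
Conditions: TESCl (1.0 equiv), imidazole, CH2Cl2, −78 → −30 °C
Reagents that add atoms: chlorotriethylsilane CC[Si](Cl)(CC)CC
Why: Kinetic monosilylation, because the OH remote from bromine (future O6) is less hindered and less inductively deactivated than the OH on the CH2 next to C–Br (future O15).

**Step 5**
Reactants: 7 (E)-2-bromo-4-(triethylsilyloxy)but-2-en-1-ol; 4 (E)-4-(tert-butyldimethylsilyloxy)-2-methylbut-2-enoic acid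
Product: 8 (E)-2-bromo-4-(triethylsilyloxy)but-2-en-1-yl (E)-4-(tert-butyldimethylsilyloxy)-2-methylbut-2-enoate
Conditions: EDC·HCl, DMAP, CH2Cl2, 0 °C → rt
Reagents that add atoms: none
Why: Steglich-type carbodiimide esterification of the only free OH, under neutral conditions that leave both silyl ethers, the vinyl bromide and the enoate geometry untouched.

**Step 6**
Reactants: 9 pent-4-yn-1-ol; 10 vinyl bromide
Product: 12 (E)-4-methylhepta-4,6-dien-1-ol, via alkenylalane 11 (not isolated)
Conditions: Me3Al (3 equiv), Cp2ZrCl2 (25 mol %), CH2Cl2, 0 °C → rt; then 10 (excess), Pd(PPh3)4 (5 mol %), ZnCl2, THF, rt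
Reagents that add atoms: trimethylaluminium C[Al](C)C
Why: Negishi Zr-catalysed carboalumination adds Me and Al syn with Me on the internal carbon, and the Pd-catalysed alkenyl–alkenyl coupling goes with retention, which fixes the 1(10)-E trisubstituted alkene.

**Step 7**
Reactants: 12 (E)-4-methylhepta-4,6-dien-1-ol; 8 (E)-2-bromo-4-(triethylsilyloxy)but-2-en-1-yl (E)-4-(tert-butyldimethylsilyloxy)-2-methylbut-2-enoate
Product: 14 [(2Z,6E)-10-hydroxy-7-methyl-1-(triethylsilyloxy)deca-2,6-dien-3-yl]methyl (E)-4-(tert-butyldimethylsilyloxy)-2-methylbut-2-enoate, via B-alkyl-9-BBN 13 (not isolated)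
Conditions: 9-BBN-H (2.2 equiv), THF, 0 °C → rt; then aq Cs2CO3, 8, PdCl2(dppf) (5 mol %), AsPh3, DMF, rt
Reagents that add atoms: none
Why: 9-BBN attacks only the terminal carbon of the diene to give a homoallylic borane, and the B-alkyl Suzuki–Miyaura coupling replaces Br with retention, so C3 ends up trans to C6 as in the target.

**Step 8**
Reactants: 14 the C7 primary alcohol
Product: 15 [(2Z,6E)-7-methyl-10-oxo-1-(triethylsilyloxy)deca-2,6-dien-3-yl]methyl (E)-4-(tert-butyldimethylsilyloxy)-2-methylbut-2-enoate
Conditions: Dess–Martin periodinane, NaHCO3, CH2Cl2, 0 °C → rt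
Reagents that add atoms: none
Why: Buffered Dess–Martin oxidation of the only free alcohol gives a γ,δ-unsaturated aldehyde that cannot move into conjugation, and the silyl ethers and esters are inert.

**Step 9**
Reactants: 15 the C7 aldehyde
Product: 16 [(2Z,6E,9R)-9-chloro-7-methyl-10-oxo-1-(triethylsilyloxy)deca-2,6-dien-3-yl]methyl (E)-4-(tert-butyldimethylsilyloxy)-2-methylbut-2-enoate (8R in germacrane numbering; used without chromatography)
Conditions: (5R)-5-benzyl-2,2,3-trimethylimidazolidin-4-one·TFA (10 mol %), 2,3,4,5,6,6-hexachlorocyclohexa-2,4-dien-1-one (1.2 equiv), acetone, −30 °C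
Reagents that add atoms: 2,3,4,5,6,6-hexachlorocyclohexa-2,4-dien-1-one O=C1C(Cl)=C(Cl)C(Cl)=C(Cl)C1(Cl)Cl
Why: Organocatalytic enamine α-chlorination, in which the benzyl group of the (5R)-catalyst shields one face of the E-enamine so that Cl+ arrives from the open face and sets C8 as R, while the mild Cl+ donor ignores the unactivated alkenes.

**Step 10**
Reactants: 16 the (R)-α-chloroaldehyde; 17 methyl propiolate
Product: 19 methyl (3S,4R,6E,10Z)-4-chloro-3-hydroxy-6-methyl-2-methylidene-10-{[(E)-4-(tert-butyldimethylsilyloxy)-2-methylbut-2-enoyl]oxymethyl}-12-(triethylsilyloxy)dodeca-6,10-dienoate, via vinylalane 18 (not isolated)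
Conditions: 17, DIBAL-H, NMO, THF, 0 °C; then 16, −78 → −20 °C; Rochelle salt
Reagents that add atoms: none
Why: Vinylalumination (a Baylis–Hillman surrogate), in which the α-aluminated acrylate adds to the very electrophilic α-chloroaldehyde under Cornforth/polar Felkin–Anh control to give the anti chlorohydrin (7S), a centre that is erased later so its ratio does not matter.

**Step 11**
Reactants: 19 the anti chlorohydrin
Product: 20 methyl 2-[(2S,3S)-3-{(2E,6Z)-2-methyl-6-{[(E)-4-(tert-butyldimethylsilyloxy)-2-methylbut-2-enoyl]oxymethyl}-8-(triethylsilyloxy)octa-2,6-dien-1-yl}oxiran-2-yl]prop-2-enoate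
Conditions: Cs2CO3, MeCN, 0 °C → rt
Reagents that add atoms: none
Why: Halohydrin-to-epoxide closure (intramolecular Williamson SN2) inverts C8, which places oxygen on C8 with the 8S configuration of the target, and anti chlorohydrin gives the trans epoxide.

**Step 12**
Reactants: 20 the vinyl epoxide TES ether
Product: 21 methyl 2-[(2S,3S)-3-{(2E,6Z)-2-methyl-6-{[(E)-4-(tert-butyldimethylsilyloxy)-2-methylbut-2-enoyl]oxymethyl}-8-oxoocta-2,6-dien-1-yl}oxiran-2-yl]prop-2-enoate
Conditions: DDQ (1.5 equiv), CH2Cl2/pH 7 buffer, 0 °C → rt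
Reagents that add atoms: none
Why: Direct DDQ oxidation of an electron-rich allylic silyl ether by hydride abstraction gives the enal at neutral pH, whereas the side-chain allylic TBS ether sits on an electron-poor enoate and does not react.

**Step 13**
Reactants: 21 the vinyl epoxide enal
Product: 24 4'-O-TBS ether of the target (6R,7S,8S), via zinc alkoxide allylzinc 22 (not isolated), via butenolide allylzinc 23 (not isolated)
Conditions: Pd(PPh3)4 (10 mol %), Et2Zn (4 equiv), THF (2 mM, 21 added over 3 h), 0 °C → rt; aq NH4Cl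
Reagents that add atoms: none
Why: Proposed new method: Pd(0) ionises the strained allylic C7–O bond of the 2-(oxiranyl)acrylate without touching C8–O; the freed C8 alkoxide lies syn to the ester on the allyl unit and closes the butenolide, and because a five-ring closure is far faster than any ten-ring closure, O8 rather than the later O6 takes C12; Et2Zn reduces the π-allylpalladium to allylzinc 23, whose ring locks the E-crotyl-type geometry, and it adds through C7 to the enal in a chair Zimmerman–Traxler transition state on the face anti to the C8 chain with all substituents pseudo-equatorial, giving 7,8-trans and 6,7-anti (6R,7S from 8S) and the exocyclic methylene; the closest known reaction types are the Pd/Et2Zn and Pd/InI umpolung allylations of aldehydes with vinyl epoxides or allylic halides, including ten-membered germacrane closures, and the Zn or Cr Barbier additions of 3-(bromomethyl)butenolides to aldehydes.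

**Step 14**
Reactants: 24 4'-O-TBS ether of the target
Product: 25 (6R,7S,8S)-6-hydroxy-15-[(E)-4-hydroxy-2-methylbut-2-enoyloxy]germacra-1(10)E,4Z,11(13)-trien-12,8-olide (CNP0326626.1)
Conditions: HF·pyridine, pyridine, THF, 0 °C
Reagents that add atoms: none
Why: Buffered fluoride desilylation removes the primary TBS ether without base (no Michael addition or relactonisation) and without free acid (no transannular cyclisation of the 1,5-diene).

**Compound list**
1 | (tert-butyldimethylsilyloxy)acetaldehyde | O=CCO[Si](C)(C)C(C)(C)C | starting material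
2 | ethyl 2-(triphenylphosphoranylidene)propanoate | CCOC(=O)C(C)=P(c1ccccc1)(c1ccccc1)c1ccccc1 | starting material
3 | ethyl (E)-4-(tert-butyldimethylsilyloxy)-2-methylbut-2-enoate | CCOC(=O)/C(C)=C/CO[Si](C)(C)C(C)(C)C | intermediate
4 | (E)-4-(tert-butyldimethylsilyloxy)-2-methylbut-2-enoic acid | OC(=O)/C(C)=C/CO[Si](C)(C)C(C)(C)C | intermediate
5 | 4-bromofuran-2(5H)-one | O=C1C=C(Br)CO1 | starting material
6 | (E)-2-bromobut-2-ene-1,4-diol (CH2OH groups cis) | OC/C=C(/Br)CO | intermediate
7 | (E)-2-bromo-4-(triethylsilyloxy)but-2-en-1-ol | CC[Si](CC)(CC)OC/C=C(/Br)CO | intermediate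
8 | (E)-2-bromo-4-(triethylsilyloxy)but-2-en-1-yl (E)-4-(tert-butyldimethylsilyloxy)-2-methylbut-2-enoate | CC[Si](CC)(CC)OC/C=C(/Br)COC(=O)/C(C)=C/CO[Si](C)(C)C(C)(C)C | intermediate
9 | pent-4-yn-1-ol | C#CCCCO | starting material
10 | vinyl bromide | C=CBr | starting material
11 | (E)-alkenylalane, O- and C-bound AlMe2 (not isolated) | C[Al](C)OCCC/C(C)=C/[Al](C)C | intermediate
12 | (E)-4-methylhepta-4,6-dien-1-ol | OCCC/C(C)=C/C=C | intermediate
13 | B-alkyl-9-BBN of 12, O-borinate (not isolated) | B1(OCCC/C(C)=C/CCB2C3CCCC2CCC3)C2CCCC1CCC2 | intermediate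
14 | [(2Z,6E)-10-hydroxy-7-methyl-1-(triethylsilyloxy)deca-2,6-dien-3-yl]methyl (E)-4-(TBSO)-2-methylbut-2-enoate | OCCC/C(C)=C/CC/C(COC(=O)/C(C)=C/CO[Si](C)(C)C(C)(C)C)=C/CO[Si](CC)(CC)CC | intermediate
15 | corresponding C7 aldehyde (10-oxo) | O=CCC/C(C)=C/CC/C(COC(=O)/C(C)=C/CO[Si](C)(C)C(C)(C)C)=C/CO[Si](CC)(CC)CC | intermediate
16 | (9R)-9-chloro-10-oxo compound (8R germacrane numbering) | O=C[C@H](Cl)C/C(C)=C/CC/C(COC(=O)/C(C)=C/CO[Si](C)(C)C(C)(C)C)=C/CO[Si](CC)(CC)CC | intermediate
17 | methyl propiolate | C#CC(=O)OC | starting material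
18 | [1-(methoxycarbonyl)vinyl]diisobutylaluminium (not isolated) | C=C(C(=O)OC)[Al](CC(C)C)CC(C)C | intermediate
19 | anti chlorohydrin, (3S,4R)-4-chloro-3-hydroxy-2-methylidene ester | COC(=O)C(=C)[C@H](O)[C@H](Cl)C/C(C)=C/CC/C(COC(=O)/C(C)=C/CO[Si](C)(C)C(C)(C)C)=C/CO[Si](CC)(CC)CC | intermediate
20 | trans-(2S,3S)-2-(oxiranyl)acrylate, O6-TES | COC(=O)C(=C)[C@@H]1O[C@H]1C/C(C)=C/CC/C(COC(=O)/C(C)=C/CO[Si](C)(C)C(C)(C)C)=C/CO[Si](CC)(CC)CC | intermediate
21 | trans-(2S,3S)-2-(oxiranyl)acrylate, C6 enal | COC(=O)C(=C)[C@@H]1O[C@H]1C/C(C)=C/CC/C(COC(=O)/C(C)=C/CO[Si](C)(C)C(C)(C)C)=C/C=O | intermediate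
22 | open-chain (8S)-ethylzinc alkoxide allylzinc, fluxional C7=C11 (not isolated) | CC[Zn]CC(C(=O)OC)=C[C@@H](O[Zn]CC)C/C(C)=C/CC/C(COC(=O)/C(C)=C/CO[Si](C)(C)C(C)(C)C)=C/C=O | intermediate
23 | (5S)-3-(ethylzinciomethyl)butenolide enal (not isolated) | CC[Zn]CC1=C[C@H](C/C(C)=C/CC/C(COC(=O)/C(C)=C/CO[Si](C)(C)C(C)(C)C)=C/C=O)OC1=O | intermediate
24 | 4'-O-TBS ether of the target (6R,7S,8S) | C=C1C(=O)O[C@H]2C/C(C)=C/CC/C(COC(=O)/C(C)=C/CO[Si](C)(C)C(C)(C)C)=C/[C@@H](O)[C@H]12 | intermediate
25 | (6R,7S,8S)-6-hydroxy-15-[(E)-4-hydroxy-2-methylbut-2-enoyloxy]germacra-1(10)E,4Z,11(13)-trien-12,8-olide | C=C1C(=O)O[C@H]2C/C(C)=C/CC/C(COC(=O)/C(C)=C/CO)=C/[C@@H](O)[C@H]12 | target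

**Total step count:** 14. **Longest linear sequence:** 11 (steps 3, 4, 5, 7–14; the same length via steps 1, 2, 5, 7–14).

**Steps most likely to fail**

Step 13.
- Risks:
  - Pd(0) may also ionise the C15 allylic ester.
  - The δ-oxido allylzinc may eliminate to a 2-vinylacrylate.
  - Attack through C13 would give a 12-membered ring.
  - Oligomers or a cis-fused product may form.
- Fallback: it sets out from 21 and forms the two rings one after the other, without palladium. MgBr2·OEt2 in Et2O/THF opens the epoxide at C7, and the magnesium alkoxide on O8 lactonises. Bromide-mediated allylic transposition then gives the conjugated primary bromide, the bromomethyl butenolide F1. CrCl2 in THF/DMF at high dilution (Nozaki–Hiyama allylation; allylic esters are untouched and the Cr(III) alkoxide on O6 is inert) closes C6–C7. This comes back to the route at 24.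

Step 7.
- Risks:
  - The 2-bromoallylic ester may ionise to a π-allyl complex.
  - It may lose carboxylate from the alkenylpalladium to give an allene before transmetalation.
- Fallback: it sets out from 12 and 7 and installs the side chain only after the palladium step. Compound 12 is acetylated (Ac2O, pyridine) to the dienyl acetate F2. F2 is hydroborated and coupled with the free bromo alcohol 7, which has no allylic leaving group, to give the allylic alcohol F3. F3 is esterified with acid 4 (EDC, DMAP) to the acetate ester F4. K2CO3 in MeOH at 0 °C removes the unhindered primary acetate much faster than it cleaves the α-methyl enoate. This comes back to the route at 14.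

Step 10.
- Risks:
  - The vinylalane may add sluggishly.
  - Residual hydride may reduce the aldehyde.
  - The Lewis-acidic aluminium may epimerise the α-chloroaldehyde.
- Fallback: it sets out from 16 and builds the acrylate by a masked-acrylate aldol. The lithium enolate of methyl 3-(dimethylamino)propanoate (LDA, THF, −78 °C) adds to 16 to give the amino chlorohydrin F5. MeI converts F5 into the ammonium iodide F6. K2CO3 in MeCN then effects Hofmann elimination to the acrylate and epoxide closure in the same pot. This comes back to the route at 20.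

**Further compounds**
F1 | step 13 | (5S)-3-(bromomethyl)-5-substituted furan-2(5H)-one bearing the C6 enal and the TBS-protected side chain | BrCC1=C[C@H](C/C(C)=C/CC/C(COC(=O)/C(C)=C/CO[Si](C)(C)C(C)(C)C)=C/C=O)OC1=O
F2 | step 7 | (E)-4-methylhepta-4,6-dien-1-yl acetate | CC(=O)OCCC/C(C)=C/C=C
F3 | step 7 | (4E,8Z)-8-(hydroxymethyl)-4-methyl-10-(triethylsilyloxy)deca-4,8-dien-1-yl acetate | CC(=O)OCCC/C(C)=C/CC/C(CO)=C/CO[Si](CC)(CC)CC
F4 | step 7 | O-acetate of 14 | CC(=O)OCCC/C(C)=C/CC/C(COC(=O)/C(C)=C/CO[Si](C)(C)C(C)(C)C)=C/CO[Si](CC)(CC)CC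
F5 | step 10 | anti chlorohydrin aldol with 2-(dimethylaminomethyl) group (C2 epimers) | COC(=O)C(CN(C)C)[C@H](O)[C@H](Cl)C/C(C)=C/CC/C(COC(=O)/C(C)=C/CO[Si](C)(C)C(C)(C)C)=C/CO[Si](CC)(CC)CC
F6 | step 10 | trimethylammonium iodide of F5 | COC(=O)C(C[N+](C)(C)C)[C@H](O)[C@H](Cl)C/C(C)=C/CC/C(COC(=O)/C(C)=C/CO[Si](C)(C)C(C)(C)C)=C/CO[Si](CC)(CC)CC.[I-]
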